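**Strategy.** Each dihydrobenzofuran is cut at its C3–aryl bond to a trans-2-aryl-2,3-dihydrobenzofuran-3-carboxylic acid, and each acid at C3–C3a to a (2R)-flavanone. The furan ring O1–C2–C3–C3a–C7a is a chroman-4-one with one ring carbon excised: PhI(OAc)2 in acidic trimethyl orthoformate shifts ring A from the carbonyl carbon to C3, which forms C3–C3a, contracts the pyranone, extrudes C4 as the ester and relays the C2 configuration to a trans C3 in one operation. The precursor, (R)-7-bromo-5-methoxy-2-(4-methoxyphenyl)chroman-4-one, comes from catalytic asymmetric arylation of a chromone common to both units; decarboxylative arylations and a Heck reaction complete the skeleton.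

Key step: step 5

Assumption: (R)-MeO-F12-BIPHEP (2,2'-bis[bis(3,4,5-trifluorophenyl)phosphino]-6,6'-dimethoxy-1,1'-biphenyl) is taken to give the (R)-flavanones, by analogy with the facial sense of biaryl bisphosphine–rhodium catalysts on cyclic enones; the sense would be checked on the first batch by circular dichroism and the (S)-ligand used if it were opposite.

Abbreviations: NHPI = N-hydroxyphthalimide; DIC = N,N'-diisopropylcarbodiimide; dppBz = 1,2-bis(diphenylphosphino)benzene; dtbbpy = 4,4'-di-tert-butyl-2,2'-bipyridine.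

**Route**

Step 1
Reactants: 1 1-(4-bromo-2,6-difluorophenyl)ethan-1-one
Product: 2 1-(4-bromo-2,6-dimethoxyphenyl)ethan-1-one
Conditions: NaOMe (3 equiv), DMSO/MeOH, 60 °C
Reagents that add atoms: sodium methoxide, [Na+].[O-]C
Why: Twofold nucleophilic aromatic substitution (SNAr), in which both fluorides are ortho to the acetyl group and fluoride is a far better leaving group than the para bromide in addition–elimination, so only the C–F bonds should be exchanged.

Step 2
Reactants: 2 1-(4-bromo-2,6-dimethoxyphenyl)ethan-1-one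
Product: 3 1-(4-bromo-2-hydroxy-6-methoxyphenyl)ethan-1-one
Conditions: BCl3 (1.2 equiv), CH2Cl2, −78 → 0 °C; H2O
Reagents that add atoms: none
Why: Chelation-controlled Lewis-acid ether cleavage, in which boron bound to the carbonyl oxygen delivers chloride to the methyl of one ortho methoxy group and the resulting six-membered aryloxyboron chelate ties up the reagent and protects the second ether.

Step 3
Reactants: 3 1-(4-bromo-2-hydroxy-6-methoxyphenyl)ethan-1-one, 4 N,N-dimethylformamide dimethyl acetal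
Product: 6 7-bromo-5-methoxy-4H-chromen-4-one, via enaminone 5 (not isolated)
Conditions: 4 (2 equiv), toluene, 100 °C; concentrate; conc. HCl, CH2Cl2, 25 °C
Reagents that add atoms: none
Why: Enaminone route to chromones, in which condensation of the acetyl methyl group with the amide acetal gives enaminone 5 and acid then promotes conjugate addition of the phenol and loss of dimethylamine to close the pyranone ring.

Step 4
Reactants: 6 7-bromo-5-methoxy-4H-chromen-4-one, 7 4-methoxyphenylboronic acid
Product: 8 (R)-7-bromo-5-methoxy-2-(4-methoxyphenyl)chroman-4-one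
Conditions: 7 (2 equiv), [Rh(OH)(cod)]2 (1.5 mol%), (R)-MeO-F12-BIPHEP (3.3 mol%), toluene/H2O, 25 °C
Reagents that add atoms: none
Why: Rhodium-catalysed asymmetric 1,4-addition of an arylboronic acid (Hayashi–Miyaura reaction), in which the aryl–rhodium species carrying the chiral bisphosphine inserts the C2=C3 bond on one face of the chromone and so sets C2 as (R) under catalyst control, while monovalent rhodium leaves the aryl bromide untouched.

Step 5
Reactants: 8 (R)-7-bromo-5-methoxy-2-(4-methoxyphenyl)chroman-4-one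
Product: 10 methyl (2R,3R)-6-bromo-4-methoxy-2-(4-methoxyphenyl)-2,3-dihydrobenzofuran-3-carboxylate, via enol ether 9 (not isolated)
Conditions: HC(OMe)3, H2SO4 (cat.), 25 °C; then PhI(OAc)2 (1.2 equiv), 0 → 25 °C
Reagents that add atoms: trimethyl orthoformate, COC(OC)OC
Why: Acid and the orthoformate turn the ketone into enol ether 9, PhI(OAc)2 then bonds to C3 on the face opposite the C2 aryl group, methanol caps C4 as the ketal, and the C4–C4a bond, antiperiplanar to the equatorial C3–I bond, shifts to C3 as iodobenzene leaves, after which the dimethoxycarbenium ion at C4 loses a methyl group to acetate and remains as the methyl ester. The closest known reaction type is the oxidative ring contraction of flavanones by trivalent iodine or thallium trinitrate in trimethyl orthoformate, a semipinacol-type 1,2-aryl shift of the kind seen in α-halo ketals. The dihydrofuran ring is not closed by cyclisation but arises from the six-membered ring by the 1,2-shift of the ring A carbon C4a, which forms C3–C3a and expels C4 from the ring. C2 is not touched and keeps its (R) configuration, while C3 is set by the substrate: attack of iodine anti to the aryl group followed by inversion at C3 places the ester trans, and acid-catalysed enolisation of the ester can only reinforce this more stable arrangement. The step needs migration of ring A in preference to a shift of the anisyl group from C2 to C3 or elimination to the flavone; this is secured by the diequatorial arrangement of aryl group and iodine, which aligns the ring bond and not the C2–aryl bond with the leaving group, and by the ring oxygen and the 5-methoxy group ortho to C4a, which stabilise the bridged arenium ion, while the aryl bromide is inert to the oxidant.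

Step 6
Reactants: 10 methyl (2R,3R)-6-bromo-4-methoxy-2-(4-methoxyphenyl)-2,3-dihydrobenzofuran-3-carboxylate, 11 4-methoxystyrene
Product: 12 methyl (2R,3R)-4-methoxy-2-(4-methoxyphenyl)-6-[(E)-2-(4-methoxyphenyl)ethenyl]-2,3-dihydrobenzofuran-3-carboxylate
Conditions: 11 (1.5 equiv), Pd(OAc)2 (5 mol%), P(o-tol)3 (10 mol%), Et3N, DMF, 100 °C
Reagents that add atoms: none
Why: Mizoroki–Heck reaction, in which zerovalent palladium inserts into the C–Br bond, the aryl group adds to the unsubstituted terminus of the styrene and syn β-hydride elimination gives the E-stilbene; doing it here removes the only carbon–halogen bond of this fragment before the nickel-catalysed union, and C3 stays in its thermodynamically preferred trans arrangement.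

Step 7
Reactants: 12 methyl (2R,3R)-4-methoxy-2-(4-methoxyphenyl)-6-[(E)-2-(4-methoxyphenyl)ethenyl]-2,3-dihydrobenzofuran-3-carboxylate
Product: 13 (2R,3R)-4-methoxy-2-(4-methoxyphenyl)-6-[(E)-2-(4-methoxyphenyl)ethenyl]-2,3-dihydrobenzofuran-3-carboxylic acid
Conditions: LiOH·H2O (3 equiv), THF/MeOH/H2O, 25 °C; then 1 M HCl
Reagents that add atoms: lithium hydroxide, [Li+].[OH-]
Why: Ester saponification by addition–elimination at the acyl carbon, in which C2 has no acidic hydrogen, the trans acid is the thermodynamic epimer at C3, and ring opening by β-elimination of the aryloxide would be a disfavoured retro-5-endo-trig process.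

Step 8
Reactants: 6 7-bromo-5-methoxy-4H-chromen-4-one, 14 2,4-dimethoxyphenylboronic acid
Product: 15 (R)-7-bromo-2-(2,4-dimethoxyphenyl)-5-methoxychroman-4-one
Conditions: 14 (3 equiv), [Rh(OH)(cod)]2 (2 mol%), (R)-MeO-F12-BIPHEP (4.4 mol%), toluene/H2O, 25 °C
Reagents that add atoms: none
Why: The same rhodium-catalysed asymmetric 1,4-addition as in step 4, a reaction type that accepts ortho-substituted, electron-rich arylboronic acids (used in excess against protodeboronation) and sets C2 as (R) under control of the same ligand.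

Step 9
Reactants: 15 (R)-7-bromo-2-(2,4-dimethoxyphenyl)-5-methoxychroman-4-one
Product: 17 methyl (2R,3R)-6-bromo-2-(2,4-dimethoxyphenyl)-4-methoxy-2,3-dihydrobenzofuran-3-carboxylate, via enol ether 16 (not isolated)
Conditions: HC(OMe)3, H2SO4 (cat.), 25 °C; then PhI(OAc)2 (1.1 equiv), −10 → 25 °C
Reagents that add atoms: trimethyl orthoformate, COC(OC)OC
Why: The same trivalent-iodine ring contraction as in step 5 (semipinacol-type 1,2-shift of ring A, C2 retained, C3 set trans by anti iodination and inversion), with enol ether 16 formed before the oxidant is added cold so that PhI(OAc)2 meets the much more nucleophilic enol ether and not the dimethoxyphenyl ring.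

Step 10
Reactants: 17 methyl (2R,3R)-6-bromo-2-(2,4-dimethoxyphenyl)-4-methoxy-2,3-dihydrobenzofuran-3-carboxylate
Product: 18 (2R,3R)-6-bromo-2-(2,4-dimethoxyphenyl)-4-methoxy-2,3-dihydrobenzofuran-3-carboxylic acid
Conditions: LiOH·H2O (3 equiv), THF/MeOH/H2O, 25 °C; then 1 M HCl
Reagents that add atoms: lithium hydroxide, [Li+].[OH-]
Why: Ester saponification as in step 7, with the same safeguards for C2 and C3 and no effect on the aryl bromide.

Step 11
Reactants: 18 (2R,3R)-6-bromo-2-(2,4-dimethoxyphenyl)-4-methoxy-2,3-dihydrobenzofuran-3-carboxylic acid, 19 1-bromo-3,5-dimethoxybenzene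
Product: 23 (2R,3R)-6-bromo-2-(2,4-dimethoxyphenyl)-3-(3,5-dimethoxyphenyl)-4-methoxy-2,3-dihydrobenzofuran, via N-acyloxyphthalimide 20 (not isolated), via arylmagnesium bromide 21 (not isolated), via diarylzinc 22 (not isolated)
Conditions: 18, NHPI, DIC, DMAP (cat.), CH2Cl2, 25 °C; 19, Mg, THF, 40 °C, then ZnCl2 (0.5 equiv); then Fe(acac)3 (10 mol%), dppBz (12 mol%), THF, 25 °C
Reagents that add atoms: none
Why: Iron-catalysed decarboxylative Negishi-type arylation of a redox-active ester, in which electron transfer to N-acyloxyphthalimide 20 releases CO2 and the planar benzylic C3 radical, the aryl–iron species captures it on the face away from the C2 aryl group to give the trans product, and the iron–bisphosphine catalyst is chosen because it should not insert into the aryl bromide needed for step 12.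

Step 12
Reactants: 13 (2R,3R)-4-methoxy-2-(4-methoxyphenyl)-6-[(E)-2-(4-methoxyphenyl)ethenyl]-2,3-dihydrobenzofuran-3-carboxylic acid, 23 (2R,3R)-6-bromo-2-(2,4-dimethoxyphenyl)-3-(3,5-dimethoxyphenyl)-4-methoxy-2,3-dihydrobenzofuran
Product: 27 (2R,3R)-2-(2,4-dimethoxyphenyl)-3-(3,5-dimethoxyphenyl)-4-methoxy-6-{(2R,3R)-4-methoxy-2-(4-methoxyphenyl)-6-[(E)-2-(4-methoxyphenyl)ethenyl]-2,3-dihydrobenzofuran-3-yl}-2,3-dihydrobenzofuran, via N-acyloxyphthalimide 24 (not isolated), via aryllithium 25 (not isolated), via arylzinc chloride 26 (not isolated)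
Conditions: 13, NHPI, DIC, DMAP (cat.), CH2Cl2, 25 °C; 23 (2 equiv), t-BuLi (2 equiv per bromide), THF, −78 °C, then ZnCl2; then NiCl2·glyme (20 mol%), dtbbpy (40 mol%), THF/DMF, 25 °C
Reagents that add atoms: none
Why: Nickel-catalysed decarboxylative Negishi arylation of a redox-active ester, in which bromine–lithium exchange and transmetalation give arylzinc 26, single-electron reduction of N-acyloxyphthalimide 24 by an aryl–nickel species releases CO2 and the benzylic C3 radical, and recombination at nickel with reductive elimination forms the C3–aryl bond anti to the C2 anisyl group (trans), with no carbon–halogen bond left in either partner to compete and the stilbene a poor radical acceptor.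

Step 13
Reactants: 27 (2R,3R)-2-(2,4-dimethoxyphenyl)-3-(3,5-dimethoxyphenyl)-4-methoxy-6-{(2R,3R)-4-methoxy-2-(4-methoxyphenyl)-6-[(E)-2-(4-methoxyphenyl)ethenyl]-2,3-dihydrobenzofuran-3-yl}-2,3-dihydrobenzofuran
Product: 28 (2R,3R)-2-(2,4-dihydroxyphenyl)-3-(3,5-dihydroxyphenyl)-6-{(2R,3R)-4-hydroxy-2-(4-hydroxyphenyl)-6-[(E)-2-(4-hydroxyphenyl)ethenyl]-2,3-dihydrobenzofuran-3-yl}-2,3-dihydrobenzofuran-4-ol
Conditions: BBr3 (24 equiv), CH2Cl2, −78 → 25 °C; H2O
Reagents that add atoms: none
Why: Global Lewis-acid demethylation of aryl methyl ethers, in which bromide attacks each boron-activated O-methyl group in an SN2 sense, the only other ionisable bonds are the benzylic ring C2–O bonds, whose reversible opening would re-close to the more stable trans rings under control of the untouched C3 centres, and aqueous work-up releases the eight phenols.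

**Compound list**

1 | 1-(4-bromo-2,6-difluorophenyl)ethan-1-one | CC(=O)c1c(F)cc(Br)cc1F | starting material
2 | 1-(4-bromo-2,6-dimethoxyphenyl)ethan-1-one | CC(=O)c1c(OC)cc(Br)cc1OC | intermediate
3 | 1-(4-bromo-2-hydroxy-6-methoxyphenyl)ethan-1-one | CC(=O)c1c(O)cc(Br)cc1OC | intermediate
4 | N,N-dimethylformamide dimethyl acetal | COC(OC)N(C)C | starting material
5 | (E)-1-(4-bromo-2-hydroxy-6-methoxyphenyl)-3-(dimethylamino)prop-2-en-1-one | CN(C)/C=C/C(=O)c1c(O)cc(Br)cc1OC | intermediate (not isolated)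
6 | 7-bromo-5-methoxy-4H-chromen-4-one | O=c1ccoc2cc(Br)cc(OC)c12 | intermediate
7 | 4-methoxyphenylboronic acid | COc1ccc(B(O)O)cc1 | starting material
8 | (R)-7-bromo-5-methoxy-2-(4-methoxyphenyl)chroman-4-one | O=C1C[C@H](c2ccc(OC)cc2)Oc2cc(Br)cc(OC)c12 | intermediate
9 | (R)-7-bromo-4,5-dimethoxy-2-(4-methoxyphenyl)-2H-chromene | COC1=C[C@H](c2ccc(OC)cc2)Oc2cc(Br)cc(OC)c12 | intermediate (not isolated)
10 | methyl (2R,3R)-6-bromo-4-methoxy-2-(4-methoxyphenyl)-2,3-dihydrobenzofuran-3-carboxylate | Brc1cc(OC)c2c(c1)O[C@@H](c1ccc(OC)cc1)[C@@H]2C(=O)OC | intermediate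
11 | 4-methoxystyrene | C=Cc1ccc(OC)cc1 | starting material
12 | methyl (2R,3R)-4-methoxy-2-(4-methoxyphenyl)-6-[(E)-2-(4-methoxyphenyl)ethenyl]-2,3-dihydrobenzofuran-3-carboxylate | COc1ccc(/C=C/c2cc(OC)c3c(c2)O[C@@H](c2ccc(OC)cc2)[C@@H]3C(=O)OC)cc1 | intermediate
13 | (2R,3R)-4-methoxy-2-(4-methoxyphenyl)-6-[(E)-2-(4-methoxyphenyl)ethenyl]-2,3-dihydrobenzofuran-3-carboxylic acid | COc1ccc(/C=C/c2cc(OC)c3c(c2)O[C@@H](c2ccc(OC)cc2)[C@@H]3C(=O)O)cc1 | intermediate
14 | 2,4-dimethoxyphenylboronic acid | COc1ccc(B(O)O)c(OC)c1 | starting material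
15 | (R)-7-bromo-2-(2,4-dimethoxyphenyl)-5-methoxychroman-4-one | O=C1C[C@H](c2ccc(OC)cc2OC)Oc2cc(Br)cc(OC)c12 | intermediate
16 | (R)-7-bromo-2-(2,4-dimethoxyphenyl)-4,5-dimethoxy-2H-chromene | COC1=C[C@H](c2ccc(OC)cc2OC)Oc2cc(Br)cc(OC)c12 | intermediate (not isolated)
17 | methyl (2R,3R)-6-bromo-2-(2,4-dimethoxyphenyl)-4-methoxy-2,3-dihydrobenzofuran-3-carboxylate | Brc1cc(OC)c2c(c1)O[C@@H](c1ccc(OC)cc1OC)[C@@H]2C(=O)OC | intermediate
18 | (2R,3R)-6-bromo-2-(2,4-dimethoxyphenyl)-4-methoxy-2,3-dihydrobenzofuran-3-carboxylic acid | Brc1cc(OC)c2c(c1)O[C@@H](c1ccc(OC)cc1OC)[C@@H]2C(=O)O | intermediate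
19 | 1-bromo-3,5-dimethoxybenzene | COc1cc(Br)cc(OC)c1 | starting material
20 | 1,3-dioxoisoindolin-2-yl (2R,3R)-6-bromo-2-(2,4-dimethoxyphenyl)-4-methoxy-2,3-dihydrobenzofuran-3-carboxylate | Brc1cc(OC)c2c(c1)O[C@@H](c1ccc(OC)cc1OC)[C@@H]2C(=O)ON1C(=O)c2ccccc2C1=O | intermediate (not isolated)
21 | (3,5-dimethoxyphenyl)magnesium bromide | COc1cc([Mg]Br)cc(OC)c1 | intermediate (not isolated)
22 | bis(3,5-dimethoxyphenyl)zinc | COc1cc([Zn]c2cc(OC)cc(OC)c2)cc(OC)c1 | intermediate (not isolated)
23 | (2R,3R)-6-bromo-2-(2,4-dimethoxyphenyl)-3-(3,5-dimethoxyphenyl)-4-methoxy-2,3-dihydrobenzofuran | Brc1cc(OC)c2c(c1)O[C@@H](c1ccc(OC)cc1OC)[C@@H]2c1cc(OC)cc(OC)c1 | intermediate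
24 | 1,3-dioxoisoindolin-2-yl (2R,3R)-4-methoxy-2-(4-methoxyphenyl)-6-[(E)-2-(4-methoxyphenyl)ethenyl]-2,3-dihydrobenzofuran-3-carboxylate | COc1ccc(/C=C/c2cc(OC)c3c(c2)O[C@@H](c2ccc(OC)cc2)[C@@H]3C(=O)ON2C(=O)c3ccccc3C2=O)cc1 | intermediate (not isolated)
25 | [(2R,3R)-2-(2,4-dimethoxyphenyl)-3-(3,5-dimethoxyphenyl)-4-methoxy-2,3-dihydrobenzofuran-6-yl]lithium | [Li]c1cc(OC)c2c(c1)O[C@@H](c1ccc(OC)cc1OC)[C@@H]2c1cc(OC)cc(OC)c1 | intermediate (not isolated)
26 | [(2R,3R)-2-(2,4-dimethoxyphenyl)-3-(3,5-dimethoxyphenyl)-4-methoxy-2,3-dihydrobenzofuran-6-yl]zinc chloride | Cl[Zn]c1cc(OC)c2c(c1)O[C@@H](c1ccc(OC)cc1OC)[C@@H]2c1cc(OC)cc(OC)c1 | intermediate (not isolated)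
27 | (2R,3R)-2-(2,4-dimethoxyphenyl)-3-(3,5-dimethoxyphenyl)-4-methoxy-6-{(2R,3R)-4-methoxy-2-(4-methoxyphenyl)-6-[(E)-2-(4-methoxyphenyl)ethenyl]-2,3-dihydrobenzofuran-3-yl}-2,3-dihydrobenzofuran | COc1ccc(/C=C/c2cc(OC)c3c(c2)O[C@@H](c2ccc(OC)cc2)[C@@H]3c2cc(OC)c3c(c2)O[C@@H](c2ccc(OC)cc2OC)[C@@H]3c2cc(OC)cc(OC)c2)cc1 | intermediate
28 | (2R,3R)-2-(2,4-dihydroxyphenyl)-3-(3,5-dihydroxyphenyl)-6-{(2R,3R)-4-hydroxy-2-(4-hydroxyphenyl)-6-[(E)-2-(4-hydroxyphenyl)ethenyl]-2,3-dihydrobenzofuran-3-yl}-2,3-dihydrobenzofuran-4-ol (CNP0118407.2) | Oc1ccc(/C=C/c2cc(O)c3c(c2)O[C@@H](c2ccc(O)cc2)[C@@H]3c2cc(O)c3c(c2)O[C@@H](c2ccc(O)cc2O)[C@@H]3c2cc(O)cc(O)c2)cc1 | target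

**Step count and risks**

Total step count: 13. Longest linear sequence: 9 steps (steps 1–3, 4–7, 12 and 13; the branch through steps 8–11 is equally long).

Steps most likely to fail:

1. Step 9. The oxidant may be consumed by the electron-rich dimethoxyphenyl ring, that ring may migrate from C2 to C3 in place of ring A, or acid may ionise the doubly donor-stabilised C2–O bond and erode enantiopurity. The fallback separates halogenation from rearrangement and uses no hypervalent iodine. It sets out from 15: α-bromination with PhNMe3Br3 in THF at 0 °C should give the trans bromo ketone (2S,3S)-3,7-dibromo-2-(2,4-dimethoxyphenyl)-5-methoxychroman-4-one F1, in which C2 has the same spatial arrangement as in 15 and the descriptor changes only because bromine raises the rank of C3. HC(OMe)3 and TsOH in MeOH then give the dimethyl ketal (2S,3S)-3,7-dibromo-2-(2,4-dimethoxyphenyl)-4,4,5-trimethoxychromane F2. ZnBr2 in toluene at 90 °C, the Lewis-acid 1,2-aryl shift of α-bromo ketals, contracts the ring with inversion at C3 and comes back to the route at 17.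

2. Step 11. Capture of the benzylic radical by the iron catalyst may be slow, so that the radical dimerises or is reduced, or the aryl bromide may be attacked after all. The fallback masks the bromide as a boronate during the arylation. It sets out from 18: Miyaura borylation (Pd(dppf)Cl2, B2pin2, KOAc, dioxane, 90 °C) gives (2R,3R)-2-(2,4-dimethoxyphenyl)-4-methoxy-6-(4,4,5,5-tetramethyl-1,3,2-dioxaborolan-2-yl)-2,3-dihydrobenzofuran-3-carboxylic acid F3. Its ester with NHPI, 1,3-dioxoisoindolin-2-yl (2R,3R)-2-(2,4-dimethoxyphenyl)-4-methoxy-6-(4,4,5,5-tetramethyl-1,3,2-dioxaborolan-2-yl)-2,3-dihydrobenzofuran-3-carboxylate F4, is formed in the flask with DIC and arylated with diarylzinc 22 under the nickel conditions of step 12 (NiCl2·glyme, dtbbpy, THF/DMF, 25 °C). This gives 2-[(2R,3R)-2-(2,4-dimethoxyphenyl)-3-(3,5-dimethoxyphenyl)-4-methoxy-2,3-dihydrobenzofuran-6-yl]-4,4,5,5-tetramethyl-1,3,2-dioxaborolane F5. Bromodeboronation with CuBr2 in MeOH/H2O at 80 °C comes back to the route at 23.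

3. Step 12. Bromine–lithium exchange and transmetalation of the polymethoxylated bromide may be incomplete or accompanied by proton transfer to the aryllithium, or the hindered arylzinc may transmetalate to nickel too slowly, so that the benzylic radical dimerises. The fallback is a reductive cross-electrophile coupling that needs no organometallic reagent. It sets out from 23: copper-catalysed halogen exchange (CuI, NaI, trans-N,N'-dimethylcyclohexane-1,2-diamine, dioxane, 110 °C) gives (2R,3R)-2-(2,4-dimethoxyphenyl)-3-(3,5-dimethoxyphenyl)-6-iodo-4-methoxy-2,3-dihydrobenzofuran F6. This is coupled with ester 24, made from 13 as in step 12 and isolated by filtration through silica, using NiBr2·glyme, dtbbpy and zinc dust in DMA at 25 °C, and comes back to the route at 27.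

**Further compounds**

F1 | step 9 | (2S,3S)-3,7-dibromo-2-(2,4-dimethoxyphenyl)-5-methoxychroman-4-one | O=C1[C@@H](Br)[C@H](c2ccc(OC)cc2OC)Oc2cc(Br)cc(OC)c12
F2 | step 9 | (2S,3S)-3,7-dibromo-2-(2,4-dimethoxyphenyl)-4,4,5-trimethoxychromane | COC1(OC)[C@@H](Br)[C@H](c2ccc(OC)cc2OC)Oc2cc(Br)cc(OC)c12
F3 | step 11 | (2R,3R)-2-(2,4-dimethoxyphenyl)-4-methoxy-6-(4,4,5,5-tetramethyl-1,3,2-dioxaborolan-2-yl)-2,3-dihydrobenzofuran-3-carboxylic acid | CC1(C)OB(OC1(C)C)c1cc(OC)c2c(c1)O[C@@H](c1ccc(OC)cc1OC)[C@@H]2C(=O)O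
F4 | step 11 | 1,3-dioxoisoindolin-2-yl (2R,3R)-2-(2,4-dimethoxyphenyl)-4-methoxy-6-(4,4,5,5-tetramethyl-1,3,2-dioxaborolan-2-yl)-2,3-dihydrobenzofuran-3-carboxylate | CC1(C)OB(OC1(C)C)c1cc(OC)c2c(c1)O[C@@H](c1ccc(OC)cc1OC)[C@@H]2C(=O)ON1C(=O)c2ccccc2C1=O
F5 | step 11 | 2-[(2R,3R)-2-(2,4-dimethoxyphenyl)-3-(3,5-dimethoxyphenyl)-4-methoxy-2,3-dihydrobenzofuran-6-yl]-4,4,5,5-tetramethyl-1,3,2-dioxaborolane | CC1(C)OB(OC1(C)C)c1cc(OC)c2c(c1)O[C@@H](c1ccc(OC)cc1OC)[C@@H]2c1cc(OC)cc(OC)c1
F6 | step 12 | (2R,3R)-2-(2,4-dimethoxyphenyl)-3-(3,5-dimethoxyphenyl)-6-iodo-4-methoxy-2,3-dihydrobenzofuran | Ic1cc(OC)c2c(c1)O[C@@H](c1ccc(OC)cc1OC)[C@@H]2c1cc(OC)cc(OC)c1
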